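## Structural features

The target is a germacranolide: a ten-membered carbocycle (C1–C10) with C14 on C10 and C15 on C4, and an α-methylene γ-lactone (C11–C13, ring oxygen on C6) fused across C6–C7 so that C5 and C8 lie on opposite faces of the lactone ring. Two oxiranes are fused to the large ring. The 1,10-epoxide is cis (C9 and C2 on the same side) and so descends from a Z C1=C10 olefin. The 4,5-epoxide is trans and can come from an E olefin or, with inversion at C5, from a ring-cis 4,5-diol. There are seven stereocentres (1S,4R,5R,6R,7S,8R,10R). Five of them, C4 to C8, are contiguous and all oxygen-bearing, with O6/O7 anti and O7/O8 syn along the chain, and C7 is a fully substituted carbinol between two secondary ones. The fragile groups are the α-methylene lactone and the methacrylate (Michael acceptors, not compatible with SmI2 or hot base), the two acid-labile trisubstituted epoxides with hydroxyls close by, and the tertiary allylic hydroxyl at C7. The real difficulty is to close a ten-membered ring that holds a Z trisubstituted olefin, to set the C4–C8 oxygen array in the right relative and absolute sense, and to make C12 lactonise on O6 and not on O8. The key step exploits the C1=C10 unit: C10 carries the methyl group and sits between C9 and C1, which is the pattern written when a C9 organocopper adds syn across propyne. Trapping the Z alkenylcopper at C1 with an enone then adds C2–C4 and C15, so nine skeletal carbons, the olefin geometry and two different carbonyl ends (C8, C4) arise in one flask.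

## Logic of the disconnections

36 to 35: the C1–O and C10–O bonds of the cis-oxirane are cut. The Z olefin of 35 is its only electron-rich alkene and syn oxygen transfer keeps the cis relationship, so two stereocentres and the most acid-sensitive group go last. The forward step must select one face of the ring olefin.

35 to 34 to 33: the O8–acyl bond, then the O8–Si bond. The methacrylate cannot pass base, SmI2 or fluoride, so it is added late. The acylation must distinguish the secondary O8 from the tertiary O7, and O8 must stay silylated until the lactone exists so that C12 can close only on O6.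

33 to 30 to 29 to 28: the O6–C12 bond and the oxidation level of C12, then the O6–Si and O12–benzyl bonds. The α-methylene lactone would not survive the reductive ring closure and an acyloxy group on C6 would be cleaved by it, so the lactone is carried as an allylic ether and a silyl ether. The oxidation must touch only the allylic primary alcohol beside an epoxide and a 6,7-diol.

28 to 26 (through 27): the C5–O bond of the 4,5-oxirane. A ring-cis diol gives the trans-epoxide stereospecifically when the secondary hydroxyl is made a leaving group and the tertiary oxygen displaces it with inversion. Two oxirane stereocentres become a diol that a C–C bond formation can supply. Only the C5 hydroxyl may be sulfonylated, and 26 must be the (4R,5S) isomer.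

26 to 25: the C4–C5 ring bond. Both carbons must carry oxygen, and one of them is the methyl ketone delivered by the key step, so a reductive carbonyl coupling closes the ring with no change of oxidation state. The precursor is an open chain. The step must cyclise faster than it oligomerises and give the cis-diol with O5 anti to O6.

25 to 24 to 23 to 21 (through 22) to 20: the oxidation level of C5 and the C6–O and C7–O bonds. The 6,7-anti diol is traced, through inversion at C6, to the oxirane of 21 and so to the E olefin of 20. A reagent-controlled epoxidation of a primary allylic alcohol then sets C6 and C7 absolutely. The forward steps must epoxidise only the allylic olefin, open at C5 after epoxide migration, and tell O5 from O6.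

20 to 19 to 18 to 17 + 16: the C7–C8 bond. It joins the aldehyde carbon of 17 to an alkenyl carbon of 16 by a union that ignores the ketone and the acidic C9 hydrogens. This gives two achiral fragments of similar size. The step must select the Si face of the aldehyde (8R).

16 to 15 (through 14) to 13 to 11 + 12, and 11 to 9 + 10: the C5 oxidation level, the C7–I bond, the C7–C11 bond and an ether bond. A syn stannylmetalation of an ynoate fixes the olefin geometry (iodine trans to C5), and the enyne comes from two commercial three-carbon pieces.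

17 to 8: the aldehyde is masked as the dioxolane that the organometallic chemistry requires. The unmasking must not move the β,γ-olefin into conjugation.

8 to 2 + 3 + 4 (through 7, 6, 5), and 2 to 1: the C9–C10 and C1–C2 bonds are cut. This is the only place where the Z olefin can be bought from commodity chemicals with full geometric control. 2 must have a single methylene between magnesium and the acetal carbon. The homologue with two methylenes would put an extra carbon between C10 and C8 and could not give 8.

## Other disconnections considered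

Alternative 1: The ring is cut between C4 and C5, the carbons that end as the 4,5-epoxide. In the forward step SmI2 reduces the C5 aldehyde of the open-chain keto aldehyde A2 to a ketyl, which couples with the C4 methyl ketone to give the ten-membered cis-4,5-diol A1 (6,7-acetonide, 8-OTBS, 12-OPMB).
- In its favour: ring closure and both epoxide carbons come in one step; a cis-diol is converted stereospecifically into the trans-epoxide; the Z olefin is inert to the reductant; the acetonide of A2 stiffens C6–C7 and masks the tertiary hydroxyl, which should help the closure and its facial control.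
- Against it here: two stereocentres are made in an entropically costly closure under remote control; the α-alkoxy aldehyde can epimerise; the acetonide can be removed only with acid, so it must go before the epoxide exists, which leaves four free hydroxyls to be told apart. As a centre of the plan it does not say how the C8–C4 chain and its Z olefin are made.
- Comparison: the chosen plan closes the same bond with the same reagent (step 15), so on the ring closure the alternative is its equal, and with the acetonide probably the better for rigidity. The chosen plan differs in carrying a silyl ether on O6, so that no acid is needed once the epoxide is in place, and in making the whole C8–C4 chain in one step. The mechanisms differ (ketyl coupling against polar organocopper assembly). In step count the two are complementary: a route centred on A1 still has to build the chain of A2.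

Alternative 2: The cut is the C7–C11 bond, with O6 already acylated. In the forward step CrCl2 with catalytic NiCl2 turns the 2-bromoacrylate of ring ketone A4 into an alkenylchromium at C11 that adds to the C7 ketone and gives the dienolide A3, the target without its two epoxides.
- In its favour: the tertiary carbinol, the C7–C11 bond and the complete α-methylene lactone arise in one step; the tether removes any doubt between O6 and O8; no oxidation-state change is needed at C12. On the lactone this is better than the chosen plan, which spends four steps (17 to 20) on it.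
- Against it here: ketones are poor partners for alkenylchromium reagents; A4 carries two polymerisable acrylates and an epimerisable α-acyloxy ketone; the ten-membered ring with its Z and E olefins must already exist, so the hardest problem is moved upstream; both epoxides are left to substrate-controlled oxidation of A3, where the 4,5-olefin is deactivated by the allylic lactone oxygen.
- Comparison: structurally it addresses C7 and the lactone, not the ring or the chain. Mechanistically it is a polar organochromium addition. It is shorter at the end, but the chosen plan fixes four of the seven stereocentres by reagent control or stereospecific steps before the last oxidation, where the alternative trusts ring conformation three times.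

Alternative 3: The cut is the C5–C6 ring bond together with the O6–C12 lactone bond. In the forward step CrCl2 with catalytic NiCl2 converts the E alkenyl iodide of open-chain aldehyde A6 into an alkenylchromium that adds to the C6 aldehyde; the C6 alkoxide closes on the methyl ester to give the silylated dienolide A5.
- In its favour: macrocyclic alkenylchromium additions are a well-tried way to ten-membered rings; the C4=C5 geometry is fixed beforehand, so the closure makes one stereocentre and not two, a point on which it is better than the chosen closure; lactonisation in the same flask saves steps.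
- Against it here: the aldehyde of A6 is neopentyl-like and flanked by a silyloxy group, an acrylate and a methacrylate; the configuration at C6 depends on an uncertain facial bias; only the correct epimer can lactonise trans; the E alkenyl iodide cannot be derived from a C4 methyl ketone, so the chain would have to end in an alkyne at C4 and pass through carbometalation; both epoxides are again made last under substrate control.
- Comparison: it is probably the shorter route overall and equal in convergence. The chosen plan is the safer one for the 4,5-epoxide, which it derives stereospecifically from a diol.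

Key step: step 2

Remark on the chemistry: skeletal atoms are given germacrane numbers throughout (ring C1–C10, C14 on C10, C15 on C4, C11–C13 the lactone carbons).
Remark on the chemistry: the acetal organometallic is the (1,3-dioxolan-2-yl)methyl reagent 2, made from bromide 1. The 2-(1,3-dioxolan-2-yl)ethyl homologue, made from 2-(2-bromoethyl)-1,3-dioxolane, would give the oct-5-en-2-one homologue with ten skeletal carbons and cannot give 8.
Assumption: 2 needs THF for its preparation; it is used as a concentrated solution so that Et2O–Me2S remains the bulk medium of the carbocupration.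

Step 1
Reactants: 1 2-(bromomethyl)-1,3-dioxolane
Product: 2 (1,3-dioxolan-2-ylmethyl)magnesium bromide
Conditions: Mg turnings (activated with BrCH2CH2Br), THF, 25–30 °C; used as about 1 M solution
Reagents that add atoms: magnesium, [Mg]
Why: Grignard formation by insertion of magnesium into the primary C–Br bond; the cyclic acetal holds the β-oxygens in a ring, which slows β-elimination enough for the reagent to be kept in THF below 30 °C (it is also sold as a THF solution).

Step 2
Reactants: 2 (1,3-dioxolan-2-ylmethyl)magnesium bromide, 3 propyne, 4 methyl vinyl ketone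
Product: 8 (5Z)-7-(1,3-dioxolan-2-yl)-6-methylhept-5-en-2-one, via alkylcopper 5 (not isolated), via alkenylcopper 6 (not isolated), via silyl enol ether 7 (not isolated)
Conditions: CuBr·SMe2 (1.0 equiv), Et2O–Me2S, −45 °C; 3 (3 equiv), −25 °C; 4, Me3SiCl, −78 → −30 °C; NH4Cl/NH3 aq.; K2CO3, MeOH–H2O, 0 °C
Reagents that add atoms: none
Why: Transmetalation of 2 to monovalent copper gives alkylcopper 5 (RCu·MgBr2·SMe2), which adds across the triple bond of 3 in a concerted syn manner, C9 going to the internal carbon (C10) and copper to the unhindered terminal carbon (C1); this is the classical carbocupration of a 1-alkyne by an organocopper–magnesium halide reagent. The Z alkenylcopper 6 then adds 1,4 to enone 4 with retention at the metal-bearing carbon (C1–C2 bond), Me3SiCl accelerating the addition and trapping the enolate as silyl enol ether 7, which is cleaved to 8 on work-up; the closest known reaction type is this same one-flask carbocupration/conjugate addition sequence. No ring is closed and no stereocentre is formed; the stereochemical element is the C1=C10 geometry, which is Z because C9 and copper arrive on the same side of the alkyne and copper is replaced by C2 without isomerisation. Three selectivities are needed: regiochemistry of the addition (secured by the terminal alkyne), syn addition faster than metalation of the acidic alkyne C–H (secured by the non-basic RCu·MgBr2 species in ether–dimethyl sulfide), and 1,4- over 1,2-addition (secured by copper and Me3SiCl). The dioxolane is inert to all the organometallic species and delivers C8 at the aldehyde oxidation level, distinct from the C4 ketone.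

Step 3
Reactants: 9 2,3-dibromoprop-1-ene, 10 (4-methoxyphenyl)methanol
Product: 11 1-{[(2-bromoprop-2-en-1-yl)oxy]methyl}-4-methoxybenzene
Conditions: NaH, THF–DMF, 0 °C; then 9, 0 °C → rt
Reagents that add atoms: none
Why: Williamson ether synthesis; the alkoxide of 10 displaces the allylic bromide by SN2 while the vinylic bromide is inert.

Step 4
Reactants: 11 1-{[(2-bromoprop-2-en-1-yl)oxy]methyl}-4-methoxybenzene, 12 methyl prop-2-ynoate
Product: 13 methyl 5-[(4-methoxybenzyl)oxy]-4-methylidenepent-2-ynoate
Conditions: Pd(PPh3)2Cl2 (3 mol %), CuI (5 mol %), K2CO3, THF, 40 °C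
Reagents that add atoms: none
Why: Sonogashira coupling of a 2-bromoalkene with a terminal alkyne (C7–C11 bond); an inorganic base is used because amines add to propiolates.

Step 5
Reactants: 13 methyl 5-[(4-methoxybenzyl)oxy]-4-methylidenepent-2-ynoate
Product: 15 methyl (2E)-3-iodo-5-[(4-methoxybenzyl)oxy]-4-methylidenepent-2-enoate, via vinylstannane 14 (not isolated)
Conditions: Bu3SnH, LDA, THF, −78 °C; CuBr·SMe2, −78 °C; 13, MeOH (2 equiv), −78 °C; then I2 (3 equiv), −78 → 0 °C; Na2S2O3 aq.
Reagents that add atoms: iodine, II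
Why: Syn stannylcupration of the ynoate puts tin on the β carbon (C7) and copper on the α carbon, and protonation at −78 °C with retention gives the kinetic E vinylstannane 14 (tin trans to the ester). Iododestannylation then proceeds with retention, so iodine ends trans to C5 and C11 cis to C5.

Step 6
Reactants: 15 methyl (2E)-3-iodo-5-[(4-methoxybenzyl)oxy]-4-methylidenepent-2-enoate
Product: 16 (2E)-3-iodo-5-[(4-methoxybenzyl)oxy]-4-methylidenepent-2-en-1-ol
Conditions: iBu2AlH (2.2 equiv), CH2Cl2, −78 °C; Rochelle salt aq.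
Reagents that add atoms: none
Why: 1,2-Reduction of the enoate to the allylic alcohol; the alkenyl iodide and the olefin geometry are untouched at −78 °C.

Step 7
Reactants: 8 (5Z)-7-(1,3-dioxolan-2-yl)-6-methylhept-5-en-2-one
Product: 17 (3Z)-3-methyl-7-oxooct-3-enal
Conditions: oxalic acid (10% aq.) on SiO2, CH2Cl2, 0 °C → rt; filtered and used at once
Reagents that add atoms: water, O
Why: Mild heterogeneous acetal hydrolysis; the β,γ-unsaturated aldehyde is kept away from base and strong acid, which would move the C1=C10 olefin into conjugation, and the ketone is unaffected.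

Step 8
Reactants: 17 (3Z)-3-methyl-7-oxooct-3-enal, 16 (2E)-3-iodo-5-[(4-methoxybenzyl)oxy]-4-methylidenepent-2-en-1-ol
Product: 18 (5Z,8R,9E)-8,11-dihydroxy-9-{3-[(4-methoxybenzyl)oxy]prop-1-en-2-yl}-6-methylundeca-5,9-dien-2-one
Conditions: CrCl2 (4 equiv), chiral sulfonamide–oxazoline ligand (4.4 equiv), Et3N, THF, rt; NiCl2 (5 mol %), 16, then 17, rt
Reagents that add atoms: none
Why: Asymmetric Nozaki–Hiyama–Kishi alkenylation: zerovalent nickel inserts into the C–I bond, transmetalation to trivalent chromium gives a non-basic alkenylchromium that adds to the aldehyde but not to the ketone, with retention of the olefin geometry (C7–C8 bond). The ligand enantiomer is chosen to direct the alkenyl group to the Si face of the aldehyde, which gives 8R; any 8S material becomes a separable diastereomer after step 11.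

Step 9
Reactants: 18 (5Z,8R,9E)-8,11-dihydroxy-9-{3-[(4-methoxybenzyl)oxy]prop-1-en-2-yl}-6-methylundeca-5,9-dien-2-one
Product: 19 (5Z,8R,9E)-8,11-bis[(tert-butyldimethylsilyl)oxy]-9-{3-[(4-methoxybenzyl)oxy]prop-1-en-2-yl}-6-methylundeca-5,9-dien-2-one
Conditions: tBuMe2SiOTf (2.5 equiv), 2,6-lutidine, CH2Cl2, −78 °C
Reagents that add atoms: tert-butyldimethylsilyl trifluoromethanesulfonate, CC(C)(C)[Si](C)(C)OS(=O)(=O)C(F)(F)F
Why: Silylation of both hydroxyls; at −78 °C with a pyridine base the alcohols react much faster than the ketone enolises.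

Step 10
Reactants: 19 (5Z,8R,9E)-8,11-bis[(tert-butyldimethylsilyl)oxy]-9-{3-[(4-methoxybenzyl)oxy]prop-1-en-2-yl}-6-methylundeca-5,9-dien-2-one
Product: 20 (5Z,8R,9E)-8-[(tert-butyldimethylsilyl)oxy]-11-hydroxy-9-{3-[(4-methoxybenzyl)oxy]prop-1-en-2-yl}-6-methylundeca-5,9-dien-2-one
Conditions: HF·pyridine, pyridine, THF, 0 °C
Reagents that add atoms: none
Why: Selective desilylation; the primary allylic silyl ether at O5 is cleaved much faster than the hindered secondary one at O8, which must stay until the lactone is closed.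

Step 11
Reactants: 20 (5Z,8R,9E)-8-[(tert-butyldimethylsilyl)oxy]-11-hydroxy-9-{3-[(4-methoxybenzyl)oxy]prop-1-en-2-yl}-6-methylundeca-5,9-dien-2-one
Product: 21 (5Z,8R)-8-[(tert-butyldimethylsilyl)oxy]-8-[(2R,3S)-3-(hydroxymethyl)-2-{3-[(4-methoxybenzyl)oxy]prop-1-en-2-yl}oxiran-2-yl]-6-methyloct-5-en-2-one
Conditions: Ti(OiPr)4 (0.2 equiv), L-(+)-diethyl tartrate (0.24 equiv), tBuOOH, 4 Å MS, CH2Cl2, −20 °C
Reagents that add atoms: tert-butyl hydroperoxide, CC(C)(C)OO
Why: Sharpless asymmetric epoxidation of a primary allylic alcohol; the titanium tartrate delivers oxygen only to the C6=C7 olefin held by the C5 hydroxyl, from the face that L-(+)-tartrate selects (oxirane 6S,7R), so C7 is set under reagent control. The other two olefins have no directing hydroxyl, and the 8S diastereomer is removed here by chromatography.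

Step 12
Reactants: 21 (5Z,8R)-8-[(tert-butyldimethylsilyl)oxy]-8-[(2R,3S)-3-(hydroxymethyl)-2-{3-[(4-methoxybenzyl)oxy]prop-1-en-2-yl}oxiran-2-yl]-6-methyloct-5-en-2-one
Product: 23 (5Z,8R,9R,10R)-8-[(tert-butyldimethylsilyl)oxy]-9,10,11-trihydroxy-9-{3-[(4-methoxybenzyl)oxy]prop-1-en-2-yl}-6-methylundec-5-en-2-one, via terminal epoxide 22 (not isolated)
Conditions: NaOH (0.5 M aq.), tBuOH, 70 °C
Reagents that add atoms: water (delivered as hydroxide), O
Why: Payne rearrangement and opening: the C5 alkoxide attacks C6 with inversion to give terminal epoxide 22, which hydroxide opens at the primary C5. C6 is thus inverted (S to R) and C7 keeps its oxygen, which gives the 6,7-anti diol; hydroxide is a hard nucleophile and should not attack the vinyl oxirane in the SN2' sense.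

Step 13
Reactants: 23 (5Z,8R,9R,10R)-8-[(tert-butyldimethylsilyl)oxy]-9,10,11-trihydroxy-9-{3-[(4-methoxybenzyl)oxy]prop-1-en-2-yl}-6-methylundec-5-en-2-one
Product: 24 (5Z,8R,9S,10R)-8-[(tert-butyldimethylsilyl)oxy]-9-hydroxy-9-{3-[(4-methoxybenzyl)oxy]prop-1-en-2-yl}-6-methyl-10,11-bis[(triethylsilyl)oxy]undec-5-en-2-one
Conditions: Et3SiCl (2.5 equiv), imidazole, DMAP (cat.), DMF, 0 °C → rt
Reagents that add atoms: chlorotriethylsilane, CC[Si](CC)(CC)Cl
Why: Silylation of the primary (O5) and secondary (O6) hydroxyls; the tertiary C7 hydroxyl does not react under these conditions. O6 is made an ether because an acyl group there would be cleaved reductively in step 15.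

Step 14
Reactants: 24 (5Z,8R,9S,10R)-8-[(tert-butyldimethylsilyl)oxy]-9-hydroxy-9-{3-[(4-methoxybenzyl)oxy]prop-1-en-2-yl}-6-methyl-10,11-bis[(triethylsilyl)oxy]undec-5-en-2-one
Product: 25 (2S,3S,4R,6Z)-4-[(tert-butyldimethylsilyl)oxy]-3-hydroxy-3-{3-[(4-methoxybenzyl)oxy]prop-1-en-2-yl}-6-methyl-10-oxo-2-[(triethylsilyl)oxy]undec-6-enal
Conditions: (COCl)2 (4 equiv), DMSO (8 equiv), CH2Cl2, −78 → −35 °C; Et3N, −78 → 0 °C
Reagents that add atoms: none
Why: Swern oxidation applied directly to a primary triethylsilyl ether, which is cleaved and oxidised in the same flask while secondary silyl ethers and the tertiary alcohol are untouched. This frees and oxidises C5 in one step; the cold amine work-up limits epimerisation at C6.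

Step 15
Reactants: 25 (2S,3S,4R,6Z)-4-[(tert-butyldimethylsilyl)oxy]-3-hydroxy-3-{3-[(4-methoxybenzyl)oxy]prop-1-en-2-yl}-6-methyl-10-oxo-2-[(triethylsilyl)oxy]undec-6-enal
Product: 26 (1(10)Z,4R,5S,6R,7S,8R)-8-[(tert-butyldimethylsilyl)oxy]-12-[(4-methoxybenzyl)oxy]-6-[(triethylsilyl)oxy]germacra-1(10),11(13)-diene-4,5,7-triol
Conditions: SmI2 (3 equiv), THF, 0.002 M, slow addition of 25, rt; NaHCO3 aq.
Reagents that add atoms: none
Why: Intramolecular SmI2 pinacol coupling: the aldehyde is reduced to a ketyl that adds to the samarium-bound C4 ketone (C4–C5 bond, ten-membered ring), high dilution favouring cyclisation. The new C5–O bond is expected anti to the non-chelating C6 silyloxy group (Felkin–Anh-type arrangement, C6–O anti to the forming bond). The ring-cis relation of the two new hydroxyls is expected from a transition state in which both oxygens are bound to trivalent samarium, but it is the less secure element in a ring of this size.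

Step 16
Reactants: 26 (1(10)Z,4R,5S,6R,7S,8R)-8-[(tert-butyldimethylsilyl)oxy]-12-[(4-methoxybenzyl)oxy]-6-[(triethylsilyl)oxy]germacra-1(10),11(13)-diene-4,5,7-triol
Product: 28 (1(10)Z,4R,5R,6R,7S,8R)-8-[(tert-butyldimethylsilyl)oxy]-4,5-epoxy-12-[(4-methoxybenzyl)oxy]-6-[(triethylsilyl)oxy]germacra-1(10),11(13)-dien-7-ol, via mesylate 27 (not isolated)
Conditions: MsCl, Et3N, CH2Cl2, −20 °C; then K2CO3, MeOH, 0 °C
Reagents that add atoms: none
Why: Only the secondary C5 hydroxyl is sulfonylated (the C4 and C7 hydroxyls are tertiary); the C4 alkoxide then displaces the mesylate by intramolecular SN2 with inversion at C5. The ring-cis diol thus gives the trans-epoxide (4R,5R) stereospecifically, and no acid is needed afterwards.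

Step 17
Reactants: 28 (1(10)Z,4R,5R,6R,7S,8R)-8-[(tert-butyldimethylsilyl)oxy]-4,5-epoxy-12-[(4-methoxybenzyl)oxy]-6-[(triethylsilyl)oxy]germacra-1(10),11(13)-dien-7-ol
Product: 29 (1(10)Z,4R,5R,6R,7S,8R)-8-[(tert-butyldimethylsilyl)oxy]-4,5-epoxy-6-[(triethylsilyl)oxy]germacra-1(10),11(13)-diene-7,12-diol
Conditions: DDQ, CH2Cl2–pH 7 buffer, 0 °C
Reagents that add atoms: none
Why: Oxidative cleavage of the 4-methoxybenzyl ether under buffered, near-neutral conditions that spare the epoxide, the silyl ethers and the olefins.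

Step 18
Reactants: 29 (1(10)Z,4R,5R,6R,7S,8R)-8-[(tert-butyldimethylsilyl)oxy]-4,5-epoxy-6-[(triethylsilyl)oxy]germacra-1(10),11(13)-diene-7,12-diol
Product: 30 (1(10)Z,4R,5R,6R,7R,8R)-8-[(tert-butyldimethylsilyl)oxy]-4,5-epoxygermacra-1(10),11(13)-diene-6,7,12-triol
Conditions: HF·pyridine, pyridine, THF, 0 °C
Reagents that add atoms: none
Why: Selective removal of the triethylsilyl ether at O6 in the presence of the hindered tert-butyldimethylsilyl ether at O8; buffered fluoride is tolerated by trisubstituted epoxides, and base is avoided so that the epoxy alcohol cannot undergo Payne migration.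

Step 19
Reactants: 30 (1(10)Z,4R,5R,6R,7R,8R)-8-[(tert-butyldimethylsilyl)oxy]-4,5-epoxygermacra-1(10),11(13)-diene-6,7,12-triol
Product: 33 (1(10)Z,4R,5R,6R,7R,8R)-8-[(tert-butyldimethylsilyl)oxy]-4,5-epoxy-7-hydroxygermacra-1(10),11(13)-dien-12,6-olide, via enal 31 (not isolated), via lactol 32 (not isolated)
Conditions: MnO2 (activated, excess), CH2Cl2, rt
Reagents that add atoms: none
Why: MnO2 oxidises only the allylic primary alcohol to enal 31; the C6 hydroxyl closes the five-membered lactol 32, which is oxidised on to the α-methylene lactone (oxidative lactonisation of a 2-methylene-1,4-diol). O8 is still silylated, so the lactone can form only on O6.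

Step 20
Reactants: 33 (1(10)Z,4R,5R,6R,7R,8R)-8-[(tert-butyldimethylsilyl)oxy]-4,5-epoxy-7-hydroxygermacra-1(10),11(13)-dien-12,6-olide
Product: 34 (1(10)Z,4R,5R,6R,7S,8R)-4,5-epoxy-7,8-dihydroxygermacra-1(10),11(13)-dien-12,6-olide
Conditions: HF·pyridine, THF, rt
Reagents that add atoms: none
Why: Fluoride-mediated desilylation under mildly acidic, non-nucleophilic conditions; these are preferred to basic fluoride, which would add to the α-methylene lactone.

Step 21
Reactants: 34 (1(10)Z,4R,5R,6R,7S,8R)-4,5-epoxy-7,8-dihydroxygermacra-1(10),11(13)-dien-12,6-olide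
Product: 35 (1(10)Z,4R,5R,6R,7S,8R)-4,5-epoxy-7-hydroxy-8-(methacryloyloxy)germacra-1(10),11(13)-dien-12,6-olide
Conditions: methacrylic anhydride, Et3N, DMAP (cat.), CH2Cl2, 0 °C → rt
Reagents that add atoms: methacrylic anhydride, C=C(C)C(=O)OC(=O)C(C)=C
Why: DMAP-catalysed acylation of the secondary C8 hydroxyl; the tertiary C7 hydroxyl is not acylated under these conditions.

Step 22
Reactants: 35 (1(10)Z,4R,5R,6R,7S,8R)-4,5-epoxy-7-hydroxy-8-(methacryloyloxy)germacra-1(10),11(13)-dien-12,6-olide
Product: 36 (1S,4R,5R,6R,7S,8R,10R)-1,10:4,5-diepoxy-7-hydroxy-8-(methacryloyloxy)germacr-11(13)-en-12,6-olide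
Conditions: mCPBA, NaHCO3, CH2Cl2, 0 °C
Reagents that add atoms: 3-chloroperoxybenzoic acid, O=C(OO)c1cccc(Cl)c1
Why: Prilezhaev epoxidation of the only electron-rich olefin (the acrylate-type alkenes are inert to peracid); syn oxygen transfer turns the Z olefin into the cis-epoxide. The oxidant can reach only the outer face of the olefin in the ten-membered ring, and this is expected, but not assured, to give the (1S,10R) isomer.

Compound list

1 | 2-(bromomethyl)-1,3-dioxolane | BrCC1OCCO1 | starting material
2 | (1,3-dioxolan-2-ylmethyl)magnesium bromide | Br[Mg]CC1OCCO1 | intermediate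
3 | propyne | CC#C | starting material
4 | methyl vinyl ketone (but-3-en-2-one) | CC(=O)C=C | starting material
5 | (1,3-dioxolan-2-ylmethyl)copper, as its MgBr2·SMe2 complex | [Cu]CC1OCCO1 | intermediate
6 | [(1Z)-3-(1,3-dioxolan-2-yl)-2-methylprop-1-en-1-yl]copper | [Cu]/C=C(C)\CC1OCCO1 | intermediate
7 | {[(5Z)-7-(1,3-dioxolan-2-yl)-6-methylhepta-2,5-dien-2-yl]oxy}trimethylsilane (enol ether geometry not defined) | CC(O[Si](C)(C)C)=CC/C=C(C)\CC1OCCO1 | intermediate
8 | (5Z)-7-(1,3-dioxolan-2-yl)-6-methylhept-5-en-2-one | CC(=O)CC/C=C(C)\CC1OCCO1 | intermediate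
9 | 2,3-dibromoprop-1-ene | C=C(Br)CBr | starting material
10 | (4-methoxyphenyl)methanol | COc1ccc(CO)cc1 | starting material
11 | 1-{[(2-bromoprop-2-en-1-yl)oxy]methyl}-4-methoxybenzene | C=C(Br)COCc1ccc(OC)cc1 | intermediate
12 | methyl prop-2-ynoate | C#CC(=O)OC | starting material
13 | methyl 5-[(4-methoxybenzyl)oxy]-4-methylidenepent-2-ynoate | C=C(COCc1ccc(OC)cc1)C#CC(=O)OC | intermediate
14 | methyl (2E)-5-[(4-methoxybenzyl)oxy]-4-methylidene-3-(tributylstannyl)pent-2-enoate | COC(=O)/C=C(/[Sn](CCCC)(CCCC)CCCC)C(=C)COCc1ccc(OC)cc1 | intermediate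
15 | methyl (2E)-3-iodo-5-[(4-methoxybenzyl)oxy]-4-methylidenepent-2-enoate | COC(=O)/C=C(/I)C(=C)COCc1ccc(OC)cc1 | intermediate
16 | (2E)-3-iodo-5-[(4-methoxybenzyl)oxy]-4-methylidenepent-2-en-1-ol | OC/C=C(/I)C(=C)COCc1ccc(OC)cc1 | intermediate
17 | (3Z)-3-methyl-7-oxooct-3-enal | CC(=O)CC/C=C(C)\CC=O | intermediate
18 | (5Z,8R,9E)-8,11-dihydroxy-9-{3-[(4-methoxybenzyl)oxy]prop-1-en-2-yl}-6-methylundeca-5,9-dien-2-one | CC(=O)CC/C=C(C)\C[C@@H](O)/C(=C/CO)C(=C)COCc1ccc(OC)cc1 | intermediate
19 | (5Z,8R,9E)-8,11-bis[(tert-butyldimethylsilyl)oxy]-9-{3-[(4-methoxybenzyl)oxy]prop-1-en-2-yl}-6-methylundeca-5,9-dien-2-one | CC(=O)CC/C=C(C)\C[C@@H](O[Si](C)(C)C(C)(C)C)/C(=C/CO[Si](C)(C)C(C)(C)C)C(=C)COCc1ccc(OC)cc1 | intermediate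
20 | (5Z,8R,9E)-8-[(tert-butyldimethylsilyl)oxy]-11-hydroxy-9-{3-[(4-methoxybenzyl)oxy]prop-1-en-2-yl}-6-methylundeca-5,9-dien-2-one | CC(=O)CC/C=C(C)\C[C@@H](O[Si](C)(C)C(C)(C)C)/C(=C/CO)C(=C)COCc1ccc(OC)cc1 | intermediate
21 | (5Z,8R)-8-[(tert-butyldimethylsilyl)oxy]-8-[(2R,3S)-3-(hydroxymethyl)-2-{3-[(4-methoxybenzyl)oxy]prop-1-en-2-yl}oxiran-2-yl]-6-methyloct-5-en-2-one | CC(=O)CC/C=C(C)\C[C@@H](O[Si](C)(C)C(C)(C)C)[C@]1(C(=C)COCc2ccc(OC)cc2)O[C@H]1CO | intermediate
22 | (5Z,8R,9R)-8-[(tert-butyldimethylsilyl)oxy]-9-hydroxy-10-{[(4-methoxybenzyl)oxy]methyl}-6-methyl-9-[(2R)-oxiran-2-yl]undeca-5,10-dien-2-one (present as its alkoxide) | CC(=O)CC/C=C(C)\C[C@@H](O[Si](C)(C)C(C)(C)C)[C@@](O)(C(=C)COCc1ccc(OC)cc1)[C@H]1CO1 | intermediate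
23 | (5Z,8R,9R,10R)-8-[(tert-butyldimethylsilyl)oxy]-9,10,11-trihydroxy-9-{3-[(4-methoxybenzyl)oxy]prop-1-en-2-yl}-6-methylundec-5-en-2-one | CC(=O)CC/C=C(C)\C[C@@H](O[Si](C)(C)C(C)(C)C)[C@@](O)(C(=C)COCc1ccc(OC)cc1)[C@H](O)CO | intermediate
24 | (5Z,8R,9S,10R)-8-[(tert-butyldimethylsilyl)oxy]-9-hydroxy-9-{3-[(4-methoxybenzyl)oxy]prop-1-en-2-yl}-6-methyl-10,11-bis[(triethylsilyl)oxy]undec-5-en-2-one | CC(=O)CC/C=C(C)\C[C@@H](O[Si](C)(C)C(C)(C)C)[C@@](O)(C(=C)COCc1ccc(OC)cc1)[C@H](O[Si](CC)(CC)CC)CO[Si](CC)(CC)CC | intermediate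
25 | (2S,3S,4R,6Z)-4-[(tert-butyldimethylsilyl)oxy]-3-hydroxy-3-{3-[(4-methoxybenzyl)oxy]prop-1-en-2-yl}-6-methyl-10-oxo-2-[(triethylsilyl)oxy]undec-6-enal | CC(=O)CC/C=C(C)\C[C@@H](O[Si](C)(C)C(C)(C)C)[C@@](O)(C(=C)COCc1ccc(OC)cc1)[C@H](O[Si](CC)(CC)CC)C=O | intermediate
26 | (1(10)Z,4R,5S,6R,7S,8R)-8-[(tert-butyldimethylsilyl)oxy]-12-[(4-methoxybenzyl)oxy]-6-[(triethylsilyl)oxy]germacra-1(10),11(13)-diene-4,5,7-triol | CC(C)(C)[Si](C)(C)O[C@@H]1C/C(C)=C\CC[C@@](C)(O)[C@@H](O)[C@@H](O[Si](CC)(CC)CC)[C@]1(O)C(=C)COCc1ccc(OC)cc1 | intermediate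
27 | (1(10)Z,4R,5S,6R,7S,8R)-8-[(tert-butyldimethylsilyl)oxy]-4,7-dihydroxy-12-[(4-methoxybenzyl)oxy]-6-[(triethylsilyl)oxy]germacra-1(10),11(13)-dien-5-yl methanesulfonate | CC(C)(C)[Si](C)(C)O[C@@H]1C/C(C)=C\CC[C@@](C)(O)[C@@H](OS(C)(=O)=O)[C@@H](O[Si](CC)(CC)CC)[C@]1(O)C(=C)COCc1ccc(OC)cc1 | intermediate
28 | (1(10)Z,4R,5R,6R,7S,8R)-8-[(tert-butyldimethylsilyl)oxy]-4,5-epoxy-12-[(4-methoxybenzyl)oxy]-6-[(triethylsilyl)oxy]germacra-1(10),11(13)-dien-7-ol | CC(C)(C)[Si](C)(C)O[C@@H]1C/C(C)=C\CC[C@@]2(C)O[C@@H]2[C@@H](O[Si](CC)(CC)CC)[C@]1(O)C(=C)COCc1ccc(OC)cc1 | intermediate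
29 | (1(10)Z,4R,5R,6R,7S,8R)-8-[(tert-butyldimethylsilyl)oxy]-4,5-epoxy-6-[(triethylsilyl)oxy]germacra-1(10),11(13)-diene-7,12-diol | CC(C)(C)[Si](C)(C)O[C@@H]1C/C(C)=C\CC[C@@]2(C)O[C@@H]2[C@@H](O[Si](CC)(CC)CC)[C@]1(O)C(=C)CO | intermediate
30 | (1(10)Z,4R,5R,6R,7R,8R)-8-[(tert-butyldimethylsilyl)oxy]-4,5-epoxygermacra-1(10),11(13)-diene-6,7,12-triol | CC(C)(C)[Si](C)(C)O[C@@H]1C/C(C)=C\CC[C@@]2(C)O[C@@H]2[C@@H](O)[C@]1(O)C(=C)CO | intermediate
31 | (1(10)Z,4R,5R,6R,7R,8R)-8-[(tert-butyldimethylsilyl)oxy]-4,5-epoxy-6,7-dihydroxygermacra-1(10),11(13)-dien-12-al | CC(C)(C)[Si](C)(C)O[C@@H]1C/C(C)=C\CC[C@@]2(C)O[C@@H]2[C@@H](O)[C@]1(O)C(=C)C=O | intermediate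
32 | (1(10)Z,4R,5R,6R,7R,8R)-8-[(tert-butyldimethylsilyl)oxy]-4,5:6,12-diepoxygermacra-1(10),11(13)-diene-7,12-diol (lactol, C12 epimers) | CC(C)(C)[Si](C)(C)O[C@@H]1C/C(C)=C\CC[C@@]2(C)O[C@@H]2[C@H]2OC(O)C(=C)[C@@]21O | intermediate
33 | (1(10)Z,4R,5R,6R,7R,8R)-8-[(tert-butyldimethylsilyl)oxy]-4,5-epoxy-7-hydroxygermacra-1(10),11(13)-dien-12,6-olide | CC(C)(C)[Si](C)(C)O[C@@H]1C/C(C)=C\CC[C@@]2(C)O[C@@H]2[C@H]2OC(=O)C(=C)[C@@]21O | intermediate
34 | (1(10)Z,4R,5R,6R,7S,8R)-4,5-epoxy-7,8-dihydroxygermacra-1(10),11(13)-dien-12,6-olide | O[C@@H]1C/C(C)=C\CC[C@@]2(C)O[C@@H]2[C@H]2OC(=O)C(=C)[C@@]21O | intermediate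
35 | (1(10)Z,4R,5R,6R,7S,8R)-4,5-epoxy-7-hydroxy-8-(methacryloyloxy)germacra-1(10),11(13)-dien-12,6-olide | C=C(C)C(=O)O[C@@H]1C/C(C)=C\CC[C@@]2(C)O[C@@H]2[C@H]2OC(=O)C(=C)[C@@]21O | intermediate
36 | (1S,4R,5R,6R,7S,8R,10R)-1,10:4,5-diepoxy-7-hydroxy-8-(methacryloyloxy)germacr-11(13)-en-12,6-olide (CNP0228789.1) | C=C(C)C(=O)O[C@@H]1C[C@@]2(C)O[C@H]2CC[C@@]2(C)O[C@@H]2[C@H]2OC(=O)C(=C)[C@@]21O | target

Total step count: 22. Longest linear sequence: 19 steps (steps 3–6, then 8–22); the line through the key step (steps 1, 2, 7, 8–22) has 18.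

Least certain steps

Step 2 (key step). The most likely failure is slow syn addition to 3, with competing metalation of the alkyne and thermal β-elimination of 5, because 2 brings THF into a reaction that runs best in ether, and because 5 has oxygen β to copper. The fallback avoids carbocupration and sets the Z olefin with a stereodefined enol phosphate. It sets out from 2: methyl acetoacetate is converted (NaH, ClP(O)(OEt)2, Et2O, 0 °C) into methyl (2Z)-3-[(diethoxyphosphoryl)oxy]but-2-enoate F1, and 2 is cross-coupled with it (Fe(acac)3 cat., THF–NMP, −20 °C) with retention to give methyl (2Z)-4-(1,3-dioxolan-2-yl)-3-methylbut-2-enoate F2, in which C9 is cis to the ester carbon (C2). Reduction with iBu2AlH gives (2Z)-4-(1,3-dioxolan-2-yl)-3-methylbut-2-en-1-ol F3, and CBr4/PPh3 gives 2-[(2Z)-4-bromo-2-methylbut-2-en-1-yl]-1,3-dioxolane F4. Alkylation of ethyl acetoacetate (NaOEt, EtOH) gives ethyl (4Z)-2-acetyl-6-(1,3-dioxolan-2-yl)-5-methylhex-4-enoate F5, and saponification with decarboxylation at pH 4 returns to the route at 8.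

Step 15. The uncertain process is stereocontrol at C4 during ring closure: the face of the ketone that bonds to the ketyl is set only by the conformation of a forming ten-membered ring, so a ring-trans diol may be formed, alongside intermolecular coupling if dilution is insufficient. The fallback makes the epoxide from the E olefin and not from the diol. It sets out from 25: should the closure give a trans-diol, for example (1(10)Z,4R,5R,6R,7S,8R)-8-[(tert-butyldimethylsilyl)oxy]-12-[(4-methoxybenzyl)oxy]-6-[(triethylsilyl)oxy]germacra-1(10),11(13)-diene-4,5,7-triol F11, it is converted with 1,1'-thiocarbonyldiimidazole into its 4,5-O-thiocarbonyl derivative F12. Corey–Winter elimination (1,3-dimethyl-2-phenyl-1,3,2-diazaphospholidine, 40 °C) is a stereospecific syn elimination and gives (1(10)Z,4E,6R,7S,8R)-8-[(tert-butyldimethylsilyl)oxy]-12-[(4-methoxybenzyl)oxy]-6-[(triethylsilyl)oxy]germacra-1(10),4,11(13)-trien-7-ol F13; either trans-diol converges on this olefin. HF·pyridine frees O6 to give (1(10)Z,4E,6R,7R,8R)-8-[(tert-butyldimethylsilyl)oxy]-12-[(4-methoxybenzyl)oxy]germacra-1(10),4,11(13)-triene-6,7-diol F14. VO(acac)2/tBuOOH then epoxidises only the olefin allylic to the C6 hydroxyl, in the threo sense expected for an allylic alcohol with a cis substituent (C15), to give (1(10)Z,4R,5R,6R,7R,8R)-8-[(tert-butyldimethylsilyl)oxy]-4,5-epoxy-12-[(4-methoxybenzyl)oxy]germacra-1(10),11(13)-diene-6,7-diol F15. DDQ returns to the route at 30.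

Step 8. The risk is poor enantiofacial control at the aldehyde (the ligand was developed for other iodoalkenes, and the free hydroxyl of 16 can compete for chromium), together with slow coupling of a hindered dienyl iodide. The fallback gives up catalyst control and resolves through diastereomers. It sets out from 17 and 16: coupling without ligand (CrCl2, NiCl2 cat., DMSO) gives 18 together with its enantiomer (5Z,8S,9E)-8,11-dihydroxy-9-{3-[(4-methoxybenzyl)oxy]prop-1-en-2-yl}-6-methylundeca-5,9-dien-2-one F7. The pair is taken through steps 9 and 10, which also give (5Z,8S,9E)-8,11-bis[(tert-butyldimethylsilyl)oxy]-9-{3-[(4-methoxybenzyl)oxy]prop-1-en-2-yl}-6-methylundeca-5,9-dien-2-one F8 and (5Z,8S,9E)-8-[(tert-butyldimethylsilyl)oxy]-11-hydroxy-9-{3-[(4-methoxybenzyl)oxy]prop-1-en-2-yl}-6-methylundeca-5,9-dien-2-one F9. The reagent-controlled epoxidation of step 11 then gives 21 and its C8 epimer (5Z,8S)-8-[(tert-butyldimethylsilyl)oxy]-8-[(2R,3S)-3-(hydroxymethyl)-2-{3-[(4-methoxybenzyl)oxy]prop-1-en-2-yl}oxiran-2-yl]-6-methyloct-5-en-2-one F10, which are diastereomers and separable; the route is rejoined at 21.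

Step 7. The risk is migration of the C1=C10 double bond into conjugation with the new aldehyde (and loss of the Z geometry) during hydrolysis, since a dioxolane needs more forcing acid than the β,γ-unsaturated aldehyde tolerates. The fallback changes the masking group before any aldehyde is set free. It sets out from 8: acetal exchange (MeOH, HC(OMe)3, PPTS, rt) gives (5Z)-8,8-dimethoxy-6-methyloct-5-en-2-one F6, which is hydrolysed under much milder conditions (Amberlyst-15, wet acetone, 0 °C); the solution of 17 is used directly in step 8.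

Step 22. The risk is poor or wrong facial selectivity in the epoxidation of the ring olefin, which rests on ring conformation alone. The fallback uses delivery from a neighbouring hydroxyl and reverses the order of the last two steps. It sets out from 34: VO(acac)2/tBuOOH, directed by the homoallylic C8 hydroxyl, epoxidises C1=C10 from the face that this hydroxyl can reach, to give (1S,4R,5R,6R,7S,8R,10R)-1,10:4,5-diepoxy-7,8-dihydroxygermacr-11(13)-en-12,6-olide F16, and acylation as in step 21 returns to the route at 36. The two reagents need not share a facial preference, so between them both faces are probed.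

Further compounds

F1 | step 2 | methyl (2Z)-3-[(diethoxyphosphoryl)oxy]but-2-enoate | COC(=O)/C=C(C)\OP(=O)(OCC)OCC
F2 | step 2 | methyl (2Z)-4-(1,3-dioxolan-2-yl)-3-methylbut-2-enoate | COC(=O)/C=C(C)\CC1OCCO1
F3 | step 2 | (2Z)-4-(1,3-dioxolan-2-yl)-3-methylbut-2-en-1-ol | OC/C=C(C)\CC1OCCO1
F4 | step 2 | 2-[(2Z)-4-bromo-2-methylbut-2-en-1-yl]-1,3-dioxolane | BrC/C=C(C)\CC1OCCO1
F5 | step 2 | ethyl (4Z)-2-acetyl-6-(1,3-dioxolan-2-yl)-5-methylhex-4-enoate | CCOC(=O)C(C(C)=O)C/C=C(C)\CC1OCCO1
F6 | step 7 | (5Z)-8,8-dimethoxy-6-methyloct-5-en-2-one | CC(=O)CC/C=C(C)\CC(OC)OC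
F7 | step 8 | (5Z,8S,9E)-8,11-dihydroxy-9-{3-[(4-methoxybenzyl)oxy]prop-1-en-2-yl}-6-methylundeca-5,9-dien-2-one | CC(=O)CC/C=C(C)\C[C@H](O)/C(=C/CO)C(=C)COCc1ccc(OC)cc1
F8 | step 8 | (5Z,8S,9E)-8,11-bis[(tert-butyldimethylsilyl)oxy]-9-{3-[(4-methoxybenzyl)oxy]prop-1-en-2-yl}-6-methylundeca-5,9-dien-2-one | CC(=O)CC/C=C(C)\C[C@H](O[Si](C)(C)C(C)(C)C)/C(=C/CO[Si](C)(C)C(C)(C)C)C(=C)COCc1ccc(OC)cc1
F9 | step 8 | (5Z,8S,9E)-8-[(tert-butyldimethylsilyl)oxy]-11-hydroxy-9-{3-[(4-methoxybenzyl)oxy]prop-1-en-2-yl}-6-methylundeca-5,9-dien-2-one | CC(=O)CC/C=C(C)\C[C@H](O[Si](C)(C)C(C)(C)C)/C(=C/CO)C(=C)COCc1ccc(OC)cc1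
F10 | step 8 | (5Z,8S)-8-[(tert-butyldimethylsilyl)oxy]-8-[(2R,3S)-3-(hydroxymethyl)-2-{3-[(4-methoxybenzyl)oxy]prop-1-en-2-yl}oxiran-2-yl]-6-methyloct-5-en-2-one | CC(=O)CC/C=C(C)\C[C@H](O[Si](C)(C)C(C)(C)C)[C@]1(C(=C)COCc2ccc(OC)cc2)O[C@H]1CO
F11 | step 15 | (1(10)Z,4R,5R,6R,7S,8R)-8-[(tert-butyldimethylsilyl)oxy]-12-[(4-methoxybenzyl)oxy]-6-[(triethylsilyl)oxy]germacra-1(10),11(13)-diene-4,5,7-triol | CC(C)(C)[Si](C)(C)O[C@@H]1C/C(C)=C\CC[C@@](C)(O)[C@H](O)[C@@H](O[Si](CC)(CC)CC)[C@]1(O)C(=C)COCc1ccc(OC)cc1
F12 | step 15 | 4,5-O-thiocarbonyl derivative (cyclic thionocarbonate) of F11 | CC(C)(C)[Si](C)(C)O[C@@H]1C/C(C)=C\CC[C@@]2(C)OC(=S)O[C@@H]2[C@@H](O[Si](CC)(CC)CC)[C@]1(O)C(=C)COCc1ccc(OC)cc1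
F13 | step 15 | (1(10)Z,4E,6R,7S,8R)-8-[(tert-butyldimethylsilyl)oxy]-12-[(4-methoxybenzyl)oxy]-6-[(triethylsilyl)oxy]germacra-1(10),4,11(13)-trien-7-ol | CC(C)(C)[Si](C)(C)O[C@@H]1C/C(C)=C\CC/C(C)=C/[C@@H](O[Si](CC)(CC)CC)[C@]1(O)C(=C)COCc1ccc(OC)cc1
F14 | step 15 | (1(10)Z,4E,6R,7R,8R)-8-[(tert-butyldimethylsilyl)oxy]-12-[(4-methoxybenzyl)oxy]germacra-1(10),4,11(13)-triene-6,7-diol | CC(C)(C)[Si](C)(C)O[C@@H]1C/C(C)=C\CC/C(C)=C/[C@@H](O)[C@]1(O)C(=C)COCc1ccc(OC)cc1
F15 | step 15 | (1(10)Z,4R,5R,6R,7R,8R)-8-[(tert-butyldimethylsilyl)oxy]-4,5-epoxy-12-[(4-methoxybenzyl)oxy]germacra-1(10),11(13)-diene-6,7-diol | CC(C)(C)[Si](C)(C)O[C@@H]1C/C(C)=C\CC[C@@]2(C)O[C@@H]2[C@@H](O)[C@]1(O)C(=C)COCc1ccc(OC)cc1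
F16 | step 22 | (1S,4R,5R,6R,7S,8R,10R)-1,10:4,5-diepoxy-7,8-dihydroxygermacr-11(13)-en-12,6-olide | O[C@@H]1C[C@@]2(C)O[C@H]2CC[C@@]2(C)O[C@@H]2[C@H]2OC(=O)C(=C)[C@@]21O
A1 | alternative 1 | (1(10)Z,4R,5S,6R,7R,8R)-8-O-(tert-butyldimethylsilyl)-6,7-O-isopropylidene-12-O-(4-methoxybenzyl)germacra-1(10),11(13)-diene-4,5,6,7,8,12-hexol (cis-4,5-diol) | CC(C)(C)[Si](C)(C)O[C@@H]1C/C(C)=C\CC[C@@](C)(O)[C@@H](O)[C@H]2OC(C)(C)O[C@]21C(=C)COCc1ccc(OC)cc1
A2 | alternative 1 | (4S,5R)-5-[(1R,3Z)-1-[(tert-butyldimethylsilyl)oxy]-3-methyl-7-oxooct-3-en-1-yl]-5-{3-[(4-methoxybenzyl)oxy]prop-1-en-2-yl}-2,2-dimethyl-1,3-dioxolane-4-carbaldehyde | CC(=O)CC/C=C(C)\C[C@@H](O[Si](C)(C)C(C)(C)C)[C@]1(C(=C)COCc2ccc(OC)cc2)OC(C)(C)O[C@@H]1C=O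
A3 | alternative 2 | (1(10)Z,4E,6R,7S,8R)-7-hydroxy-8-(methacryloyloxy)germacra-1(10),4,11(13)-trien-12,6-olide | C=C(C)C(=O)O[C@@H]1C/C(C)=C\CC/C(C)=C/[C@H]2OC(=O)C(=C)[C@@]21O
A4 | alternative 2 | (1(10)Z,4E,6R,8R)-8-(methacryloyloxy)-7-oxo-11,12,13-trinorgermacra-1(10),4-dien-6-yl 2-bromoprop-2-enoate | C=C(C)C(=O)O[C@@H]1C/C(C)=C\CC/C(C)=C/[C@@H](OC(=O)C(Br)=C)C1=O
A5 | alternative 3 | (1(10)Z,4E,6R,7S,8R)-8-(methacryloyloxy)-7-[(triethylsilyl)oxy]germacra-1(10),4,11(13)-trien-12,6-olide | C=C(C)C(=O)O[C@@H]1C/C(C)=C\CC/C(C)=C/[C@H]2OC(=O)C(=C)[C@@]21O[Si](CC)(CC)CC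
A6 | alternative 3 | methyl 2-[(2S,3R,5Z,9E)-10-iodo-5,9-dimethyl-3-(methacryloyloxy)-1-oxo-2-[(triethylsilyl)oxy]deca-5,9-dien-2-yl]prop-2-enoate | I/C=C(\C)CC/C=C(C)\C[C@@H](OC(=O)C(C)=C)[C@](O[Si](CC)(CC)CC)(C=O)C(=C)C(=O)OC
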